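## Structural features

Atom labels used throughout: ring C1–C6 (C1 carries the side chain, C2 the ring O-angelate, C3 the ketone, C4 the methyl C15 and one epoxide terminus, C5 the other terminus, C6 is CH2); side chain C7 (sp2, =C14H2), C8 (O-angelate), C9–C13 (CH2–CH=CMe2); β is the ring face that carries C7. The target is a bisabolane in which a cyclohexanone ring is joined at C1 to the fully substituted trigonal C7, which also bears the exocyclic methylene C14 and the carbinol carbon C8 with its homoprenyl tail. Four ring stereocentres are locked to one another: C1 (side chain β), C2 (O-angelate α, trans to the C1 substituent) and the C4–C5 epoxide (oxygen β, cis to the C1 substituent), with the C3 carbonyl between C2 and C4. The fifth stereocentre, C8 (S), stands alone, 1,3 to C1 across the planar C7, so no ring centre can relay to it. Fragile groups are the two angelates (Z to E isomerisation, base), the α-acyloxy ketone (epimerisable C2, acyl shifts), the α,β-epoxy ketone, the allylic ester at C8, and three alkenes of which C10=C11 is the most nucleophilic, so no undirected electrophilic oxidation is possible once the tail is present. The ring centres are the easier part because each can be set from C1 by a cyclic, substrate-controlled step; the real difficulty is C8, a secondary O-bearing carbon bonded to the hindered C7 on one side and to a linear CH2–CH=CMe2 unit on the other, which allyl-metal chemistry would attach through its tertiary carbon, and whose configuration must come from a reagent. The key step exploits exactly this C7(sp2)–C8(sp3, O) linkage: an oxygenated carbon next to an alkenyl carbon is the retron of a 1,2-shift of an alkenyl group from boron onto an α-oxygenated carbanion, so C8 can arrive with C9–C13 already attached and its configuration fixed by the lithiating reagent.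

## Logic of the disconnections

20 to 19. Cut: the ester bond between O2 and its angeloyl group. Reason: the α-acyloxy ketone is the most base-labile unit of 20 and the angelate the most isomerisable, so this bond is made last. Gain: 19 has one free hydroxyl and needs no protecting group. Demand: acylation of a hindered ketol without Z to E isomerisation of the acyl donor and without epimerisation at C2.

19 to 17 (through 18). Cut: the C2–O bond. Reason: C4 is quaternary, so the C3 ketone of 17 can enolise only toward C2, and the C1 substituent shields one face of that enolate. Gain: one stereocentre and one oxygen fewer. Demand: oxygen transfer anti to the C1 substituent, and a base that spares the C8 ester.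

17 to 15 (through 16). Change: C3=O back to C3–O–Si (C3–H restored, O–Si added). Reason: C3 must stay at the carbinol level while organolithium and palladium chemistry is done, and the same carbinol directed the epoxide earlier. Gain: 15 carries no carbonyl that a carbanion could attack. Demand: desilylation beside an epoxide and an ester, then a non-acidic oxidation.

15 to 14. Cut: the O8–acyl ester bond. Reason: 14 has a single free hydroxyl, so the first angelate is placed without any selectivity question as soon as C8 exists. Demand: as for the last step.

14 to 8 plus 10 (through 11, 12, 13). Cut: the C7–C8 bond, together with the C8–O bond, which in the forward sense replaces a C8–B bond. Reason: this is the bond between the fully substituted C7 and the one stereocentre the ring cannot control; cutting here instead of at C8–C9 keeps the CH2–CH=CMe2 unit out of any allyl-metal step and lets C8 enter as a configurationally defined carbanion. Gain: 14 falls into a nine-carbon ring boronate 8 (C1–C7, C14, C15) and an achiral six-carbon ester 10 (C8–C13); the C8 problem reduces to the choice of a diamine. Demand: a boronate complex between two hindered partners, migration of the alkenyl carbon with inversion at C8, and survival of the epoxide and silyl ether.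

8 to 7 to 5 (through 6). Cut: the C7–B bond, then the C7–O (triflate) bond back to the C7=O of a methyl ketone. Reason: a methyl ketone is the simplest precursor of a 1-substituted vinyl metal, and its methyl becomes C14. Demand: enolisation at CH3 and not at C1, which would erase the C1 configuration.

5 to 4. Reconnection: C7=O back to C7=CH2, an isopropenyl group. Reason: 4 then has the carbon skeleton of a commercial monoterpene; one carbon is excised in the forward direction. Demand: the isopropenyl alkene must by then be the only C=C, which fixes the order epoxidation before cleavage.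

4 to 3 to 2 to 1. Cut: the O–Si bond, then both epoxide C–O bonds (C4–O, C5–O), then the C3–H bond. Reason: the epoxide oxygen is cis to the C1 substituent, the opposite of what conjugate epoxidation of an enone would give; a C3 hydroxyl cis to the C1 substituent can deliver oxygen to that face, and that hydroxyl comes from 1,2-reduction of the enone 1, which already holds C1 correctly. Gain: all ring stereocentres except C2 trace back to the single centre of 1. Demand: cis-selective hydride delivery and a hydroxyl-directed epoxidation that ignores the isopropenyl alkene.

10 to 9. Cut: the ester C–O bond. Reason: 9 is a commercial alcohol that already contains C8–C13 with the trisubstituted alkene in place.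

## Other disconnections considered

Alternative 1: the first that comes to mind. Cut C8–C9. The isopropenyl methyl of 1 is oxidised to the 2-substituted acrolein A1 and a prenyl nucleophile is added to the aldehyde, with the ring oxygenated as in the chosen plan. It is about two steps shorter on paper. The chosen plan is preferred on mechanistic grounds: prenyl metals react through a six-membered transition state that bonds their tertiary carbon to the aldehyde, which would give the branched instead of the linear C9–C10=C11 chain. Regiochemistry and C8 configuration would therefore both rest on a special allyl-transfer reagent acting 1,3 to the nearest stereocentre, on an aldehyde that is also a Michael acceptor at C14. In the chosen plan C8 is bonded to C9 before it becomes a stereocentre.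

Alternative 2: Cut C1–C7. The side-chain alkenyl bromide A2 is lithiated, transmetalated to copper and added to the epoxy enone A3, and the enolate is trapped with an oxygen electrophile. This would join a seven- and an eight-carbon fragment and set C1 and C2 in one operation. The chosen plan is preferred because the alkenyl group would have to enter C1 syn to the epoxide oxygen of A3, whereas approach anti to the three-membered ring is expected on steric and electrostatic grounds, so the step is stereochemically mismatched. A3 is also one elimination away from a phenol, needs about five steps in enantiopure form, and its α,β-epoxy ketone is open to reductive cleavage by electron-rich cuprates.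

Alternative 3: Cut the ring bonds C1–C6 and C2–C3. Diels–Alder addition of isoprene to the α′-silyloxy vinyl ketone A4 under chelation control would build the ring and relay the C8 configuration to C1, giving the cyclohexene A5. The chosen plan is preferred because A5 has no oxygen at C2, C3, C4 or C5. These would have to be introduced by allylic oxidation and epoxidation in the presence of the more nucleophilic C10=C11 alkene, the C7 ketone would have to be methylenated between two epimerisable centres (C1 and C8), and the step count rises well above that of the chosen plan.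

Key step: step 8

Remark: compound names use the atom labels defined under "Structural features" (not the conventional bisabolane numbering); (+)-sparteine is taken as a commercial reagent, and its enantiomer would give the 8R series.

## Route

Step 1
Reactants: 1 (R)-(−)-carvone
Product: 2 (−)-cis-carveol
Conditions: NaBH4, CeCl3·7H2O, MeOH, 0 °C
Reagents that add atoms: none
Why: Luche 1,2-reduction; the cerium-activated borohydride attacks only the enone carbonyl, and axial delivery to the half-chair with the C1 isopropenyl group pseudo-equatorial should give the pseudo-equatorial C3–OH, cis to the C1 substituent (β).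

Step 2
Reactants: 2 (−)-cis-carveol
Product: 3 cis-carveol β-epoxide
Conditions: VO(acac)2 (cat.), t-BuOOH, CH2Cl2, 0 °C → rt
Reagents that add atoms: tert-butyl hydroperoxide, CC(C)(C)OO
Why: Vanadium-catalysed hydroxyl-directed epoxidation; the vanadate ester of the allylic C3–OH delivers the peroxide oxygen to the same (β) face of C4=C5, setting C4 and C5 cis to the C1 substituent, while the remote, non-allylic isopropenyl alkene is not epoxidised under these conditions.

Step 3
Reactants: 3 cis-carveol β-epoxide
Product: 4 C3 TBS ether
Conditions: TBSOTf, 2,6-lutidine, CH2Cl2, −78 → 0 °C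
Reagents that add atoms: tert-butyldimethylsilyl triflate, CC(C)(C)[Si](C)(C)OS(=O)(=O)C(F)(F)F
Why: Silylation of the hindered secondary alcohol with the silyl triflate; it masks the only acidic and oxidisable group for steps 4–8 and holds C3 at the carbinol level.

Step 4
Reactants: 4 C3 TBS ether
Product: 5 methyl ketone
Conditions: OsO4 (cat.), NaIO4, 2,6-lutidine, dioxane–H2O (3:1), rt
Reagents that add atoms: sodium periodate (terminal oxidant; supplies the carbonyl O through the Os=O it regenerates), [Na+].[O-]I(=O)(=O)=O
Why: Lemieux–Johnson oxidative cleavage (Os-catalysed dihydroxylation, periodate glycol fission) of the only C=C left in the molecule; the former isopropenyl methyl stays on C7 and becomes C14, and the =CH2 carbon is excised.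

Step 5
Reactants: 5 methyl ketone
Product: 7 enol triflate, via potassium enolate 6 (not isolated)
Conditions: KHMDS, THF, −78 °C; then PhNTf2, −78 → −30 °C
Reagents that add atoms: N-phenylbis(trifluoromethanesulfonimide), O=S(=O)(N(c1ccccc1)S(=O)(=O)C(F)(F)F)C(F)(F)F
Why: Kinetic deprotonation of a methyl ketone by the hindered amide base at −78 °C should take a CH3 proton and not the tertiary C1–H, and the terminal enolate is O-sulfonylated by the triflimide; C1 keeps its configuration because it is not deprotonated.

Step 6
Reactants: 7 enol triflate
Product: 8 alkenyl pinacol boronate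
Conditions: B2pin2, PdCl2(PPh3)2 (cat.), PPh3, KOPh, toluene, 50 °C
Reagents that add atoms: bis(pinacolato)diboron, CC1(C)OB(OC1(C)C)B1OC(C)(C)C(C)(C)O1
Why: Miyaura borylation of an alkenyl triflate (oxidative addition, phenoxide-assisted transmetalation, reductive elimination) with retention of the 1,1-disubstituted alkene; this turns C7 into the migrating terminus for the key step.

Step 7
Reactants: 9 4-methylpent-3-en-1-ol
Product: 10 4-methylpent-3-en-1-yl 2,4,6-triisopropylbenzoate
Conditions: 2,4,6-triisopropylbenzoic acid, PPh3, DIAD, THF, 0 °C → rt
Reagents that add atoms: 2,4,6-triisopropylbenzoic acid, CC(C)c1cc(C(C)C)c(C(=O)O)c(C(C)C)c1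
Why: Mitsunobu esterification of a primary alcohol with the hindered acid; the triisopropylbenzoate directs the α-lithiation and later serves as the leaving group.

Step 8
Reactants: 10 4-methylpent-3-en-1-yl 2,4,6-triisopropylbenzoate; 8 alkenyl pinacol boronate
Product: 14 (8S)-allylic alcohol (C3 silyl ether), via lithiated benzoate 11 (not isolated), via boronate complex 12 (not isolated), via allylic boronic ester 13 (not isolated)
Conditions: 10, s-BuLi, (+)-sparteine, Et2O, −78 °C; then 8, −78 °C → rt; then NaOH, H2O2, THF–H2O, 0 °C
Reagents that add atoms: hydrogen peroxide, OO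
Why: Lithiation–borylation (1,2-metallate rearrangement of a boronate complex), the known route from α-lithiated primary O-alkyl benzoates or carbamates and alkenyl boronic esters to α-substituted allylic boronic esters. s-BuLi/(+)-sparteine removes the pro-R hydrogen of the O–CH2 group of 10 in a carbonyl-directed deprotonation to give the configurationally stable carbenoid 11, which adds to the vacant orbital on boron of 8 with retention to give 12. On warming, the alkenyl carbon C7 migrates from boron to C8 antiperiplanar to the departing triisopropylbenzoate (inversion at C8) to give 13, and alkaline peroxide then replaces boron by oxygen with retention, so the C7–C8 and C8–O bonds are both made and C8 should emerge as 8S. No ring is closed. C8 is the only new stereocentre and is controlled by the sparteine-bound organolithium alone, so the distant ring centres neither help nor erode it. The step needs attack of 11 at boron in preference to the epoxide (complexation of a boronic ester at −78 °C is expected to be far faster than epoxide opening by a hindered, stabilised carbanion) and migration of the sp2 carbon instead of a pinacol oxygen (secured by the high migratory aptitude of alkenyl groups and the good benzoate leaving group). The allylic pinacol boronate 13 is oxidised in the same flask so that no 1,3-boron shift can intervene.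

Step 9
Reactants: 14 (8S)-allylic alcohol (C3 silyl ether)
Product: 15 C8 angelate (C3 silyl ether)
Conditions: angelic acid, 2,4,6-trichlorobenzoyl chloride, Et3N, toluene, rt; then 14, 80 °C
Reagents that add atoms: angelic acid [(Z)-2-methylbut-2-enoic acid], C/C=C(/C)C(=O)O
Why: Yamaguchi-type acylation through the angelic/2,4,6-trichlorobenzoic mixed anhydride without a nucleophilic amine catalyst, the established way to angelates that avoids Z to E isomerisation of the acyl donor; no bond to C8 is broken, so its configuration is kept.

Step 10
Reactants: 15 C8 angelate (C3 silyl ether)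
Product: 16 C3 alcohol (C8 angelate)
Conditions: TBAF, AcOH, THF, rt
Reagents that add atoms: none
Why: Fluoride-mediated desilylation buffered with acetic acid, so that the liberated C3 alkoxide is protonated before it can open the epoxide or attack the ester.

Step 11
Reactants: 16 C3 alcohol (C8 angelate)
Product: 17 epoxy ketone (C8 angelate)
Conditions: Dess–Martin periodinane, NaHCO3, CH2Cl2, 0 °C → rt
Reagents that add atoms: none
Why: Dess–Martin oxidation of the secondary alcohol under buffered, non-acidic conditions should give the α,β-epoxy ketone without touching the epoxide, the ester or the alkenes.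

Step 12
Reactants: 17 epoxy ketone (C8 angelate)
Product: 19 2α-hydroxy ketone (C8 angelate), via sodium enolate 18 (not isolated)
Conditions: NaHMDS, THF, −78 °C; then 3-phenyl-2-(phenylsulfonyl)oxaziridine, −78 °C; AcOH quench
Reagents that add atoms: 3-phenyl-2-(phenylsulfonyl)oxaziridine, O=S(=O)(c1ccccc1)N1OC1c1ccccc1
Why: Davis enolate hydroxylation; C4 is quaternary, so the amide base can form only the C2 enolate of the ketone (far more acidic than the ester γ-protons), and the N-sulfonyloxaziridine should transfer oxygen to the enolate face anti to the adjacent C1 substituent, giving the 2α-OH (trans to the side chain), which is also the thermodynamically preferred diequatorial ketol.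

Step 13
Reactants: 19 2α-hydroxy ketone (C8 angelate)
Product: 20 CNP0271744.2
Conditions: angelic acid, 2,4,6-trichlorobenzoyl chloride, Et3N, toluene, rt; then 19, 80 °C
Reagents that add atoms: angelic acid [(Z)-2-methylbut-2-enoic acid], C/C=C(/C)C(=O)O
Why: The same mixed-anhydride acylation as in step 9, now on the C2 ketol; no bond to a stereocentre is broken, and the absence of a nucleophilic amine catalyst should keep both the Z-alkene of the acyl donor and the base-sensitive α-acyloxy ketone intact.

## Compound list

1 | (R)-(−)-carvone [(5R)-2-methyl-5-(prop-1-en-2-yl)cyclohex-2-en-1-one] | C=C(C)[C@@H]1CC=C(C)C(=O)C1 | starting material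
2 | (−)-cis-carveol [(1R,5R)-2-methyl-5-(prop-1-en-2-yl)cyclohex-2-en-1-ol; OH cis to isopropenyl] | C=C(C)[C@@H]1CC=C(C)[C@H](O)C1 | intermediate
3 | cis-carveol β-epoxide [(1R,2R,4S,6S)-1-methyl-4-(prop-1-en-2-yl)-7-oxabicyclo[4.1.0]heptan-2-ol; epoxide O, OH and isopropenyl on one face] | C=C(C)[C@@H]1C[C@@H]2O[C@]2(C)[C@H](O)C1 | intermediate
4 | C3 TBS ether of 3 [3β-(tert-butyldimethylsilyloxy)-4β,5β-epoxy-4-methyl-1β-(prop-1-en-2-yl)cyclohexane] | C=C(C)[C@@H]1C[C@@H]2O[C@]2(C)[C@H](O[Si](C)(C)C(C)(C)C)C1 | intermediate
5 | methyl ketone [1β-acetyl-3β-(tert-butyldimethylsilyloxy)-4β,5β-epoxy-4-methylcyclohexane] | CC(=O)[C@@H]1C[C@@H]2O[C@]2(C)[C@H](O[Si](C)(C)C(C)(C)C)C1 | intermediate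
6 | potassium enolate of 5 (terminal, C7=C14) | [K+].C=C([O-])[C@@H]1C[C@@H]2O[C@]2(C)[C@H](O[Si](C)(C)C(C)(C)C)C1 | intermediate
7 | enol triflate [1-(ring)ethenyl trifluoromethanesulfonate; ring as in 5] | C=C(OS(=O)(=O)C(F)(F)F)[C@@H]1C[C@@H]2O[C@]2(C)[C@H](O[Si](C)(C)C(C)(C)C)C1 | intermediate
8 | alkenyl pinacol boronate [2-[1-(ring)ethenyl]-4,4,5,5-tetramethyl-1,3,2-dioxaborolane; ring as in 5] | C=C(B3OC(C)(C)C(C)(C)O3)[C@@H]1C[C@@H]2O[C@]2(C)[C@H](O[Si](C)(C)C(C)(C)C)C1 | intermediate
9 | 4-methylpent-3-en-1-ol | CC(C)=CCCO | starting material
10 | 4-methylpent-3-en-1-yl 2,4,6-triisopropylbenzoate | CC(C)=CCCOC(=O)c1c(C(C)C)cc(C(C)C)cc1C(C)C | intermediate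
11 | (R)-1-lithio-4-methylpent-3-en-1-yl 2,4,6-triisopropylbenzoate, as its (+)-sparteine complex | CC(C)=CC[C@@H]([Li])OC(=O)c1c(C(C)C)cc(C(C)C)cc1C(C)C | intermediate
12 | lithium boronate complex of 11 and 8 (B bonded to C7 and C8) | [Li+].C=C([B-]3(OC(C)(C)C(C)(C)O3)[C@H](CC=C(C)C)OC(=O)c4c(C(C)C)cc(C(C)C)cc4C(C)C)[C@@H]1C[C@@H]2O[C@]2(C)[C@H](O[Si](C)(C)C(C)(C)C)C1 | intermediate
13 | (8S)-allylic pinacol boronic ester (Bpin on C8; ring as in 5) | C=C([C@H](CC=C(C)C)B3OC(C)(C)C(C)(C)O3)[C@@H]1C[C@@H]2O[C@]2(C)[C@H](O[Si](C)(C)C(C)(C)C)C1 | intermediate
14 | (8S)-allylic alcohol [ring with 3β-OTBS and 4β,5β-epoxide; C1β–C7(=CH2)–C8H(OH)–CH2CH=CMe2] | C=C([C@H](CC=C(C)C)O)[C@@H]1C[C@@H]2O[C@]2(C)[C@H](O[Si](C)(C)C(C)(C)C)C1 | intermediate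
15 | (8S)-8-O-angelate of 14 | C=C([C@H](CC=C(C)C)OC(=O)/C(C)=C\C)[C@@H]1C[C@@H]2O[C@]2(C)[C@H](O[Si](C)(C)C(C)(C)C)C1 | intermediate
16 | (8S)-8-angeloyloxy 3β-alcohol (4β,5β-epoxide) | C=C([C@H](CC=C(C)C)OC(=O)/C(C)=C\C)[C@@H]1C[C@@H]2O[C@]2(C)[C@H](O)C1 | intermediate
17 | (8S)-8-angeloyloxy 4β,5β-epoxy 3-ketone | C=C([C@H](CC=C(C)C)OC(=O)/C(C)=C\C)[C@@H]1C[C@@H]2O[C@]2(C)C(=O)C1 | intermediate
18 | sodium C2=C3 enolate of 17 | C=C([C@H](CC=C(C)C)OC(=O)/C(C)=C\C)[C@@H]1C[C@@H]2O[C@]2(C)C([O-])=C1.[Na+] | intermediate
19 | (8S)-8-angeloyloxy-4β,5β-epoxy-2α-hydroxy 3-ketone | C=C([C@H](CC=C(C)C)OC(=O)/C(C)=C\C)[C@@H]1C[C@@H]2O[C@]2(C)C(=O)[C@H]1O | intermediate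
20 | CNP0271744.2 [(1S,2S,4S,5S,8S) with the labels used here; in conventional bisabolane numbering (1S,3S,4S,6S,8S)-1,8-bis[(Z)-2-methylbut-2-enoyloxy]-3,4-epoxybisabola-7(14),10-dien-2-one] | C=C([C@H](CC=C(C)C)OC(=O)/C(C)=C\C)[C@@H]1C[C@@H]2O[C@]2(C)C(=O)[C@H]1OC(=O)/C(C)=C\C | target

## Step count and least certain steps

Total step count: 13. Longest linear sequence: 12 steps (1 to 20 through steps 1–6 and 8–13); step 7 is a one-step side branch.

Step 8 (key step). Most likely to go wrong: slow or reversible formation of the boronate complex between the hindered carbenoid and the α-branched alkenyl boronate, so that the carbenoid decomposes on warming before the 1,2-shift, or competing attack of the organolithium on the epoxide. Fallback, from 7 back to 14: buffered Dess–Martin oxidation of 9 gives 4-methylpent-3-enal F1, used at once. Nozaki–Hiyama–Kishi coupling of triflate 7 with it (CrCl2, cat. NiCl2, DMF) gives the C8-epimeric allylic alcohols F2. Dess–Martin oxidation then gives the enone F3, and Corey–Bakshi–Shibata reduction with the (R)-oxazaborolidine, in which the branched alkenyl group acts as the large substituent, should return the 8S alcohol 14.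

Step 12. Most likely to go wrong: the base or the enolate engages the C8 angelate, by Z to E isomerisation through the ester dienolate, Claisen-type attack of the C2 enolate on the ester carbonyl, or acyl migration to the new C2 alkoxide. Fallback, from 14 to 20, which hydroxylates before any angelate is present: 14 is converted to the C8 PMB ether F4 (NaH, PMBCl) and desilylated (TBAF) to the C3 alcohol F5. Dess–Martin oxidation gives the epoxy ketone F6, the hydroxylation of step 12 gives the ketol F7, and DDQ frees the diol F8. Both hydroxyls are then angeloylated in one operation under the conditions of step 13 to give 20.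

Step 13. Most likely to go wrong: slow acylation of the hindered ketol at 80 °C, which gives time for epimerisation at C2, ketol transposition and Z to E isomerisation of the activated acyl donor. Fallback, from 19 to 20, which builds the Z-alkene on the molecule: 19 is esterified with 2-[bis(2-methylphenoxy)phosphoryl]propanoic acid (DCC, cat. DMAP) to the phosphonopropionate ester F9. An Ando-type Z-selective Horner–Wadsworth–Emmons reaction with acetaldehyde (mild base, low temperature) then gives 20.

Step 5. Most likely to go wrong: proton abstraction at C1 instead of at the methyl group, leading to the internal triflate, loss of the C1 configuration or attack of the C1 enolate on the epoxide. Fallback, from 5 to 8, bypassing 7: condensation of 5 with 2,4,6-triisopropylbenzenesulfonyl hydrazide gives the trisylhydrazone F10. A Shapiro reaction (2 equiv n-BuLi, THF–TMEDA, −78 → 0 °C) generates the alkenyllithium at the methyl terminus, and trapping with 2-isopropoxy-4,4,5,5-tetramethyl-1,3,2-dioxaborolane gives 8.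

## Further compounds

F1 | step 8 | 4-methylpent-3-enal | CC(C)=CCC=O
F2 | step 8 | C8-epimeric allylic alcohols (8R/8S mixture corresponding to 14) | C=C(C(O)CC=C(C)C)[C@@H]1C[C@@H]2O[C@]2(C)[C@H](O[Si](C)(C)C(C)(C)C)C1
F3 | step 8 | C8 enone (3β-OTBS, 4β,5β-epoxide) | C=C(C(=O)CC=C(C)C)[C@@H]1C[C@@H]2O[C@]2(C)[C@H](O[Si](C)(C)C(C)(C)C)C1
F4 | step 12 | (8S)-8-O-(4-methoxybenzyl) ether of 14 | C=C([C@H](CC=C(C)C)OCc3ccc(OC)cc3)[C@@H]1C[C@@H]2O[C@]2(C)[C@H](O[Si](C)(C)C(C)(C)C)C1
F5 | step 12 | (8S)-8-O-PMB 3β-alcohol | C=C([C@H](CC=C(C)C)OCc3ccc(OC)cc3)[C@@H]1C[C@@H]2O[C@]2(C)[C@H](O)C1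
F6 | step 12 | (8S)-8-O-PMB 4β,5β-epoxy 3-ketone | C=C([C@H](CC=C(C)C)OCc3ccc(OC)cc3)[C@@H]1C[C@@H]2O[C@]2(C)C(=O)C1
F7 | step 12 | (8S)-8-O-PMB 2α-hydroxy 3-ketone | C=C([C@H](CC=C(C)C)OCc3ccc(OC)cc3)[C@@H]1C[C@@H]2O[C@]2(C)C(=O)[C@H]1O
F8 | step 12 | (8S)-2α,8-dihydroxy-4β,5β-epoxy 3-ketone | C=C([C@H](CC=C(C)C)O)[C@@H]1C[C@@H]2O[C@]2(C)C(=O)[C@H]1O
F9 | step 13 | 2-O-[2-(di-o-tolyloxyphosphoryl)propanoyl] ester of 19 | C=C([C@H](CC=C(C)C)OC(=O)/C(C)=C\C)[C@@H]1C[C@@H]2O[C@]2(C)C(=O)[C@H]1OC(=O)C(C)P(=O)(Oc3ccccc3C)Oc3ccccc3C
F10 | step 5 | 2,4,6-triisopropylbenzenesulfonyl hydrazone of 5 | CC(=NNS(=O)(=O)c3c(C(C)C)cc(C(C)C)cc3C(C)C)[C@@H]1C[C@@H]2O[C@]2(C)[C@H](O[Si](C)(C)C(C)(C)C)C1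
A1 | alternative 1 | 2-[(1R)-4-methyl-5-oxocyclohex-3-en-1-yl]prop-2-enal | C=C(C=O)[C@@H]1CC=C(C)C(=O)C1
A2 | alternative 2 | (S)-[(2-bromo-6-methylhepta-1,5-dien-3-yl)oxy](tert-butyl)dimethylsilane | C=C(Br)[C@H](CC=C(C)C)O[Si](C)(C)C(C)(C)C
A3 | alternative 2 | (1S,6S)-1-methyl-7-oxabicyclo[4.1.0]hept-3-en-2-one | C1=CC(=O)[C@@]2(C)O[C@H]2C1
A4 | alternative 3 | (S)-4-[(tert-butyldimethylsilyl)oxy]-7-methylocta-1,6-dien-3-one | C=CC(=O)[C@H](CC=C(C)C)O[Si](C)(C)C(C)(C)C
A5 | alternative 3 | (2S)-2-[(tert-butyldimethylsilyl)oxy]-5-methyl-1-[(1S)-4-methylcyclohex-3-en-1-yl]hex-4-en-1-one | O=C([C@H](CC=C(C)C)O[Si](C)(C)C(C)(C)C)[C@@H]1CC=C(C)CC1
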